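Open a ledger on Q, in which every percentage is counted, and post each mole charged to an account.

| flask | Q | E | G | remark | time |
|---|---|---|---|---|---|
| Monday's | 1.1 M | 0.23 M | 2.8 mM | run made earlier |  |
| noon | 2.3 M | 0.600 M | 6.0 mM |  | 3.0 h |
| dusk | 2.3 M | 0.230 M | 2.8 mM |  | 10 h |

Monday's run (percent of the Q charged)

| time / h | J / % | Q / % |
|---|---|---|
| 0.500 | 7.6 | 83.6 |
| 0.833 | 10.3 | 74.9 |
| 1.33 | 17.3 | 61.8 |
| 2.00 | 21.0 | 50.3 |
| 4.00 | 34.4 | 24.6 |
| 6.00 | 37.6 | 14.6 |

(each reading ± 1 percentage point)

- a reading or a percentage of J counts all its forms, free or not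
- no earlier run changes the charge of G; that part of a forecast is a guess
- no earlier run changes the charge of E; that part of a forecast is a guess

- which of the two ends with the higher amount of J, in percent of the Q charged ("neither" if they lie within 2 percentage points) (noon / dusk / neither)
- J at the end, in percent of the Q charged, noon
- J at the end, in percent of the Q charged, dusk

At Monday's last reading, 6.00 h, the books show 14.6% of Q still there, 37.6% posted to J, and 47.8% posted to accounts I can't see. Those last two entries give 0.787, and this is what I carry: the odds w, moles of Q posted to J for each mole posted elsewhere, a selectivity factor. Odds of one are the even split, the zero of my scale, and Monday's run stands below it. The same reading gives Q a first-order constant of 0.321 h⁻¹.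

Dusk has Monday's cE and cG, so I keep w and that constant, although its cQ is twice Monday's, and I reckon J at 42.2%. For noon I must guess: cG rises by a factor of 2.14 and cE by 2.61, and no run shows what either does. I let the J account grow with cG, to 0.303 h⁻¹, and take the even split, which gives 41.9%.

The forecast answers neither, with 41% at noon and 42.5% at dusk. It keeps Monday's split at noon, where I moved it, and warns “the split could shift with E or G”.

The flask gives neither: 46.5% at noon and 45.9% at dusk.

    Q → D (k = 0.140 h⁻¹)
    Q + E → L (k = 0.320 M⁻¹ h⁻¹)
    Z ⇌ J, rate k3*(cs3 - [J]) while solid is left; crystals form when [J] > cs3 (solubility = 0.0780 M, k = 5.90 h⁻¹)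
    2 Q → X (k = 5.70 × 10⁻⁵ M⁻¹ h⁻¹)
    Q + G → G + J (k = 56.0 M⁻¹ h⁻¹)

At the dusk charge, Q has half-lives of 4.4 h by the step to J, 5.0 h by the step to D and 9.4 h by the step to L, so the dusk odds start at 0.734. At their ends the books give odds of 0.921 at dusk and 1.29 at noon, against the 0.787 read from Monday's run at 6.00 h. Scaling w in proportion to cG gives a further flask, like dusk but with 0.0017 M of G, odds of 0.478, and with its 8.07% of Q left, that means 29.7% of J; that further flask holds 33.4%.

The earlier runs and the new flask come from a simulation from invented constants, noise included.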